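**Plan**

- Retrosynthesis: remove the C15 silyl group, the 7β-acetate (allylic oxidation at C7, then inversion), the C18 methyl (C4 enolate methylation) and a helper C1 carbonyl; then open rings A and B together by cutting C2–C3 and C5–C10. The resulting open chain is cut at C4=C5 (cross-metathesis), C13=C14 (olefination), C1–C2, C10–C20 and C6–C7, back to (R)-limonene.
- Enabling feature: the C19 ester on C4 lets C3–C4–C5 be a 2-(bromomethyl)acrylate (a 1,3-bis-electrophile), and a temporary C1 ketone makes C10 and C2 the two α-carbons of one carbonyl. Because C5–C10 is the bond shared by rings A and B, one enolate cascade on the open chain closes ring B (C10 to C5) and then ring A (C2 to C3).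
- Forward: limonene (C1, C7–C13, C16, C17) is allylated, ring-cleaved and elaborated at both ends; the cascade builds the trans-decalin; ketone removal, C4 methylation, C7 oxygenation and desilylation finish.
- Stereochemistry: C9 from (R)-limonene; C10 and C5 in the cascade (1,3-allylic strain in chair transition states); C4 by equatorial methylation of the ester enolate; C7 by α-face SeO2 oxidation then Mitsunobu inversion; 13E by the Horner–Wadsworth–Emmons reaction.

Key step: step 12

Remark: atoms carry labdane numbers (C1–C20); α is the ring face opposite to the C10 methyl group; TBDPSO = tert-butyl(diphenyl)silyloxy. C10 and the C1 carbinol of the open-chain intermediates are carried as epimer mixtures, because both centres become planar before or in step 12.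

**Step 1**
Reactants: 1 (R)-(+)-limonene; 2 allyl bromide
Product: 4 (4R)-4-(hexa-1,5-dien-2-yl)-1-methylcyclohex-1-ene, via 10-lithiolimonene 3 (not isolated)
Conditions: n-BuLi, TMEDA, hexane, rt; then 2, THF, −78 °C → rt
Reagents that add atoms: none
Why: Kinetic allylic lithiation of limonene by n-BuLi·TMEDA takes place at the isopropenyl methyl group to give a symmetrical 2-substituted allyllithium, and its alkylation with allyl bromide (allyl–allyl coupling) installs C6 and C5 without touching the C9 stereocentre.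

**Step 2**
Reactants: 4 (4R)-4-(hexa-1,5-dien-2-yl)-1-methylcyclohex-1-ene
Product: 5 (4R)-4-(hexa-1,5-dien-2-yl)-1-methyl-7-oxabicyclo[4.1.0]heptane (epoxide diastereomers)
Conditions: mCPBA (1.0 equiv), NaHCO3, CH2Cl2, 0 °C
Reagents that add atoms: mCPBA (3-chloroperoxybenzoic acid), O=C(OO)c1cccc(Cl)c1
Why: Prilezhaev epoxidation is fastest at the most electron-rich (trisubstituted, ring) alkene, so the 1,1-disubstituted and the monosubstituted alkenes should survive, as in the selective 1,2-epoxidation of limonene itself.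

**Step 3**
Reactants: 5 (4R)-4-(hexa-1,5-dien-2-yl)-1-methyl-7-oxabicyclo[4.1.0]heptane
Product: 7 (3R)-3-(hexa-1,5-dien-2-yl)-6-oxoheptanal, via 1,2-diol 6 (not isolated)
Conditions: H5IO6, THF/H2O, 0 °C → rt
Reagents that add atoms: water, O
Why: Periodic acid hydrolyses the epoxide and cleaves the resulting glycol (Malaprade cleavage) to the keto aldehyde, in which C9 is not enolizable.

**Step 4**
Reactants: 7 (3R)-3-(hexa-1,5-dien-2-yl)-6-oxoheptanal
Product: 8 (3S)-3-(hexa-1,5-dien-2-yl)-2-methylidene-6-oxoheptanal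
Conditions: aqueous HCHO, pyrrolidine (10 mol %), propionic acid (10 mol %), i-PrOH, 45 °C
Reagents that add atoms: formaldehyde, C=O
Why: Amine-catalysed Mannich condensation–elimination (α-methylenation of an aldehyde) turns the CH2CHO terminus into the 2-substituted acrolein that carries C20, while the methyl ketone does not react and C9 has no acidifying group.

**Step 5**
Reactants: 8 (3S)-3-(hexa-1,5-dien-2-yl)-2-methylidene-6-oxoheptanal
Product: 9 (5S)-5-(hexa-1,5-dien-2-yl)-7-hydroxy-6-methylideneoctan-2-one (C7 epimers)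
Conditions: MeTi(OiPr)3, THF, −40 → 0 °C
Reagents that add atoms: methyltitanium triisopropoxide, C[Ti](OC(C)C)(OC(C)C)OC(C)C
Why: The methyltitanium reagent adds 1,2 to aldehydes much faster than to ketones, so C2 is attached at C1 while the C13 methyl ketone survives, and the new carbinol centre is oxidised later and need not be controlled.

**Step 6**
Reactants: 9 (5S)-5-(hexa-1,5-dien-2-yl)-7-hydroxy-6-methylideneoctan-2-one; 10 triethyl phosphonoacetate
Product: 11 ethyl (2E,6S)-6-(hexa-1,5-dien-2-yl)-8-hydroxy-3-methyl-7-methylidenenon-2-enoate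
Conditions: NaH, THF, 0 → 50 °C; the minor 2Z isomer is removed by chromatography
Reagents that add atoms: none
Why: Horner–Wadsworth–Emmons olefination of the unhindered methyl ketone should favour the E enoate (ester trans to the chain), which fixes the 13E alkene of the target.

**Step 7**
Reactants: 11 ethyl (2E,6S)-6-(hexa-1,5-dien-2-yl)-8-hydroxy-3-methyl-7-methylidenenon-2-enoate
Product: 12 (2E,6S)-6-(hexa-1,5-dien-2-yl)-3-methyl-7-methylidenenon-2-ene-1,8-diol
Conditions: i-Bu2AlH, CH2Cl2, −78 → 0 °C; aqueous KNaC4H4O6 work-up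
Reagents that add atoms: none
Why: 1,2-Reduction of the α,β-unsaturated ester by i-Bu2AlH gives the allylic alcohol without touching the isolated alkenes or the alkene geometry.

**Step 8**
Reactants: 12 (2E,6S)-6-(hexa-1,5-dien-2-yl)-3-methyl-7-methylidenenon-2-ene-1,8-diol
Product: 13 (4S,7E)-9-(TBDPSO)-4-(hexa-1,5-dien-2-yl)-7-methyl-3-methylidenenon-7-en-2-ol
Conditions: TBDPSCl, imidazole, CH2Cl2, 0 °C
Reagents that add atoms: tert-butyl(chloro)diphenylsilane, CC(C)(C)[Si](Cl)(c1ccccc1)c1ccccc1
Why: Silylation with the bulky chlorosilane is selective for the primary allylic alcohol over the hindered secondary one.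

**Step 9**
Reactants: 13 (4S,7E)-9-(TBDPSO)-4-(hexa-1,5-dien-2-yl)-7-methyl-3-methylidenenon-7-en-2-ol
Product: 14 (4S,7E)-9-(TBDPSO)-4-(hexa-1,5-dien-2-yl)-7-methyl-3-methylidenenon-7-en-2-one
Conditions: Dess–Martin periodinane, CH2Cl2, 0 °C → rt
Reagents that add atoms: none
Why: Dess–Martin oxidation of the secondary allylic alcohol gives the α-methylene ketone under conditions that leave the silyl ether and the alkenes intact.

**Step 10**
Reactants: 14 (4S,7E)-9-(TBDPSO)-4-(hexa-1,5-dien-2-yl)-7-methyl-3-methylidenenon-7-en-2-one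
Product: 16 (4R,7E)-9-(TBDPSO)-4-(hexa-1,5-dien-2-yl)-3,7-dimethylnon-7-en-2-one (C3 epimers), via lithium enolate 15 (not isolated)
Conditions: LiBH(s-Bu)3, THF, −78 °C; then aqueous NH4Cl
Reagents that add atoms: none
Why: The hindered borohydride adds hydride in a 1,4 sense to the β-unsubstituted enone (conjugate reduction), and protonation of the enolate gives the α-methyl ketone as a C10 epimer mixture that converges in step 12.

**Step 11**
Reactants: 16 (4R,7E)-9-(TBDPSO)-4-(hexa-1,5-dien-2-yl)-3,7-dimethylnon-7-en-2-one; 17 methyl 2-(bromomethyl)acrylate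
Product: 18 methyl (2Z,7R)-2-(bromomethyl)-7-[(3E)-5-(TBDPSO)-3-methylpent-3-en-1-yl]-8-methyl-6-methylidene-9-oxodec-2-enoate (C8 epimers)
Conditions: second-generation Hoveyda–Grubbs catalyst, RuCl2(H2IMes)(=CH-C6H4-2-O-i-Pr) (5 mol %), excess 17, CH2Cl2, 40 °C
Reagents that add atoms: none
Why: Olefin cross-metathesis between the only monosubstituted alkene and the 2-substituted acrylate (as with methacrylates) should give the trisubstituted enoate with the chain trans to the ester, while the hindered 1,1-disubstituted and the trisubstituted alkenes stay out.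

**Step 12**
Reactants: 18 methyl (2Z,7R)-2-(bromomethyl)-7-[(3E)-5-(TBDPSO)-3-methylpent-3-en-1-yl]-8-methyl-6-methylidene-9-oxodec-2-enoate
Product: 21 methyl 15-(TBDPSO)-1-oxo-18-norlabda-8(17),13E-dien-19-oate (C4 ester α-equatorial; 5α-H; 9α-H; 10β-CH3), via potassium enolate 19 (not isolated), via monocyclic keto acrylate 20 (not isolated)
Conditions: t-BuOK (1.5 equiv), t-BuOH/THF, slow addition of 18 to a final 0.005 M, 0 °C → rt; aqueous NH4Cl
Reagents that add atoms: none
Why: t-BuOK enolizes the methyl ketone reversibly, and of the two enolates only the fully substituted C10 enolate 19 can reach the bromomethyl enoate through a six-membered transition state, so it adds to C5 (6-exo-trig Michael addition, enolexo) and the ester enolate expels bromide (net SN2′ alkylation), which closes ring B and unveils the 2-substituted acrylate 20. In 20 the ketone can enolize only toward C2, and this enolate adds to the acrylate CH2 (C3) in a 6-endo-trig (enolendo) Michael addition that closes ring A, after which proton transfer leaves the C4 ester equatorial. The closest known reaction type is the α,α′-annulation of ketones (as enolates or enamines) with 2-(bromomethyl)acrylates, a tandem SN2′ alkylation–Michael addition, applied here to a substrate whose bis-electrophile is tethered so that the first alkylation is itself a ring closure. C10 is controlled by 1,3-allylic strain in the tetrasubstituted enolate: C9–H eclipses the enolate C10=C1 bond, C8 and C11 lie on opposite faces, and the chair with the C11 side chain equatorial joins C5 to the face of C10 that C8 occupies, which leaves the C10 methyl anti to C9–H (10β-CH3, 9α-H). C5 is controlled by 1,3-allylic strain in the trisubstituted enoate (a C6–H, not C7, eclipses C5=C4 because C4 carries a cis substituent), which keeps the acrylate unit equatorial and trans to the C1 acyl group and so leads to the trans ring fusion (5α-H). The selectivities needed are reaction through the C10 and not the C2 enolate, and cyclization ahead of intermolecular alkylation or loss of HBr; the first is secured by ring size (C2 could only close eight- or ten-membered rings), the others by high dilution and the fast 6-exo closure.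

**Step 13**
Reactants: 21 methyl 15-(TBDPSO)-1-oxo-18-norlabda-8(17),13E-dien-19-oate (C4 ester α)
Product: 23 methyl 15-(TBDPSO)-18-norlabda-8(17),13E-dien-19-oate (C4 ester α-equatorial), via tosylhydrazone 22 (not isolated)
Conditions: TsNHNH2, EtOH, 70 °C; then catecholborane, CHCl3, 0 °C → rt; then NaOAc·3H2O, reflux
Reagents that add atoms: none
Why: Caglioti-type reduction, in which the tosylhydrazone is reduced by catecholborane and the derived diazene loses N2, removes the helper C1 carbonyl without a base strong enough to move the exocyclic alkene.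

**Step 14**
Reactants: 23 methyl 15-(TBDPSO)-18-norlabda-8(17),13E-dien-19-oate (C4 ester α)
Product: 25 methyl 15-(TBDPSO)labda-8(17),13E-dien-19-oate, via lithium ester enolate 24 (not isolated)
Conditions: LiN(i-Pr)2, THF, −78 → 0 °C; then MeI, DMPU, −78 → 0 °C
Reagents that add atoms: iodomethane, CI
Why: Alkylation of the exocyclic C4 ester enolate should take place on the α (equatorial) face, away from the axial C10 methyl group, so the new methyl is 4α and the ester becomes 4β (axial), as in related 4-carboalkoxy-10-methyl-trans-decalins.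

**Step 15**
Reactants: 25 methyl 15-(TBDPSO)labda-8(17),13E-dien-19-oate
Product: 26 methyl 15-(TBDPSO)-7α-hydroxylabda-8(17),13E-dien-19-oate
Conditions: SeO2 (0.3 equiv), t-BuOOH, CH2Cl2, 0 °C → rt
Reagents that add atoms: selenium dioxide, O=[Se]=O; tert-butyl hydroperoxide, CC(C)(C)OO
Why: Riley allylic oxidation (ene reaction, then 2,3-sigmatropic shift) of the exocyclic methylene attacks the ring CH2 at C7 and delivers oxygen axially on the α face, while the side-chain alkene is deactivated by its allylic oxygen as in geranyl ethers and esters.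

**Step 16**
Reactants: 26 methyl 15-(TBDPSO)-7α-hydroxylabda-8(17),13E-dien-19-oate
Product: 27 methyl 7β-acetoxy-15-(TBDPSO)labda-8(17),13E-dien-19-oate
Conditions: PPh3, DIAD, AcOH, toluene, 0 °C → rt
Reagents that add atoms: acetic acid, CC(=O)O
Why: Mitsunobu esterification displaces the activated axial 7α-oxygen by acetate with inversion (SN2, equatorial approach), which should give the 7β-acetate directly.

**Step 17**
Reactants: 27 methyl 7β-acetoxy-15-(TBDPSO)labda-8(17),13E-dien-19-oate
Product: 28 methyl 7β-acetoxy-15-hydroxylabda-8(17),13E-dien-19-oate (target)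
Conditions: Bu4NF, AcOH, THF, 0 °C → rt
Reagents that add atoms: none
Why: Fluoride cleaves the silyl ether, and buffering with acetic acid should prevent migration or loss of the C7 acetate.

**Compound list**

1 | (R)-(+)-limonene, (4R)-1-methyl-4-(prop-1-en-2-yl)cyclohex-1-ene | CC1=CC[C@@H](CC1)C(C)=C | starting material
2 | allyl bromide (3-bromoprop-1-ene) | C=CCBr | starting material
3 | 10-lithiolimonene (allyllithium at the isopropenyl methyl, TMEDA-solvated) | CC1=CC[C@@H](CC1)C(=C)C[Li] | intermediate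
4 | (4R)-4-(hexa-1,5-dien-2-yl)-1-methylcyclohex-1-ene | CC1=CC[C@@H](CC1)C(=C)CCC=C | intermediate
5 | (4R)-4-(hexa-1,5-dien-2-yl)-1-methyl-7-oxabicyclo[4.1.0]heptane (epoxide diastereomers) | CC12OC1C[C@@H](CC2)C(=C)CCC=C | intermediate
6 | (4R)-4-(hexa-1,5-dien-2-yl)-1-methylcyclohexane-1,2-diol | CC1(O)C(O)C[C@@H](CC1)C(=C)CCC=C | intermediate
7 | (3R)-3-(hexa-1,5-dien-2-yl)-6-oxoheptanal | O=CC[C@@H](CCC(C)=O)C(=C)CCC=C | intermediate
8 | (3S)-3-(hexa-1,5-dien-2-yl)-2-methylidene-6-oxoheptanal | O=CC(=C)[C@@H](CCC(C)=O)C(=C)CCC=C | intermediate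
9 | (5S)-5-(hexa-1,5-dien-2-yl)-7-hydroxy-6-methylideneoctan-2-one (C7 epimers) | CC(O)C(=C)[C@@H](CCC(C)=O)C(=C)CCC=C | intermediate
10 | triethyl phosphonoacetate | CCOC(=O)CP(=O)(OCC)OCC | starting material
11 | ethyl (2E,6S)-6-(hexa-1,5-dien-2-yl)-8-hydroxy-3-methyl-7-methylidenenon-2-enoate | CC(O)C(=C)[C@@H](CC/C(C)=C/C(=O)OCC)C(=C)CCC=C | intermediate
12 | (2E,6S)-6-(hexa-1,5-dien-2-yl)-3-methyl-7-methylidenenon-2-ene-1,8-diol | CC(O)C(=C)[C@@H](CC/C(C)=C/CO)C(=C)CCC=C | intermediate
13 | (4S,7E)-9-{[tert-butyl(diphenyl)silyl]oxy}-4-(hexa-1,5-dien-2-yl)-7-methyl-3-methylidenenon-7-en-2-ol | CC(O)C(=C)[C@@H](CC/C(C)=C/CO[Si](c1ccccc1)(c1ccccc1)C(C)(C)C)C(=C)CCC=C | intermediate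
14 | (4S,7E)-9-{[tert-butyl(diphenyl)silyl]oxy}-4-(hexa-1,5-dien-2-yl)-7-methyl-3-methylidenenon-7-en-2-one | CC(=O)C(=C)[C@@H](CC/C(C)=C/CO[Si](c1ccccc1)(c1ccccc1)C(C)(C)C)C(=C)CCC=C | intermediate
15 | lithium C10=C1 enolate of 16 (enolate geometry not defined) | CC(O[Li])=C(C)[C@@H](CC/C(C)=C/CO[Si](c1ccccc1)(c1ccccc1)C(C)(C)C)C(=C)CCC=C | intermediate
16 | (4R,7E)-9-{[tert-butyl(diphenyl)silyl]oxy}-4-(hexa-1,5-dien-2-yl)-3,7-dimethylnon-7-en-2-one (C3 epimers) | CC(=O)C(C)[C@@H](CC/C(C)=C/CO[Si](c1ccccc1)(c1ccccc1)C(C)(C)C)C(=C)CCC=C | intermediate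
17 | methyl 2-(bromomethyl)acrylate | C=C(CBr)C(=O)OC | starting material
18 | methyl (2Z,7R)-2-(bromomethyl)-7-[(3E)-5-{[tert-butyl(diphenyl)silyl]oxy}-3-methylpent-3-en-1-yl]-8-methyl-6-methylidene-9-oxodec-2-enoate (C8 epimers) | CC(=O)C(C)[C@@H](CC/C(C)=C/CO[Si](c1ccccc1)(c1ccccc1)C(C)(C)C)C(=C)CC/C=C(\CBr)C(=O)OC | intermediate
19 | potassium C10=C1 enolate of 18 (enolate geometry not defined) | CC(O[K])=C(C)[C@@H](CC/C(C)=C/CO[Si](c1ccccc1)(c1ccccc1)C(C)(C)C)C(=C)CC/C=C(\CBr)C(=O)OC | intermediate
20 | methyl 2-{2-acetyl-3-[(3E)-5-{[tert-butyl(diphenyl)silyl]oxy}-3-methylpent-3-en-1-yl]-2-methyl-4-methylidenecyclohexyl}prop-2-enoate (ring B closed, ring A open; 5α-H, 9α-H, 10β-CH3) | C=C1CC[C@@H](C(=C)C(=O)OC)[C@](C)(C(C)=O)[C@H]1CC/C(C)=C/CO[Si](c1ccccc1)(c1ccccc1)C(C)(C)C | intermediate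
21 | methyl 15-{[tert-butyl(diphenyl)silyl]oxy}-1-oxo-18-norlabda-8(17),13E-dien-19-oate (C4 ester α-equatorial, 4β-H; 5α-H, 9α-H, 10β-CH3) | C=C1CC[C@@H]2[C@](C)(C(=O)CC[C@H]2C(=O)OC)[C@H]1CC/C(C)=C/CO[Si](c1ccccc1)(c1ccccc1)C(C)(C)C | intermediate
22 | C1 tosylhydrazone of 21 | C=C1CC[C@@H]2[C@](C)(C(=NNS(=O)(=O)c3ccc(C)cc3)CC[C@H]2C(=O)OC)[C@H]1CC/C(C)=C/CO[Si](c1ccccc1)(c1ccccc1)C(C)(C)C | intermediate
23 | methyl 15-{[tert-butyl(diphenyl)silyl]oxy}-18-norlabda-8(17),13E-dien-19-oate (C4 ester α-equatorial, 4β-H) | C=C1CC[C@@H]2[C@](C)(CCC[C@H]2C(=O)OC)[C@H]1CC/C(C)=C/CO[Si](c1ccccc1)(c1ccccc1)C(C)(C)C | intermediate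
24 | lithium C4 ester enolate of 23 | C=C1CC[C@@H]2[C@](C)(CCCC2=C(O[Li])OC)[C@H]1CC/C(C)=C/CO[Si](c1ccccc1)(c1ccccc1)C(C)(C)C | intermediate
25 | methyl 15-{[tert-butyl(diphenyl)silyl]oxy}labda-8(17),13E-dien-19-oate (4α-CH3, 4β-CO2Me) | C=C1CC[C@@H]2[C@](C)(CCC[C@]2(C)C(=O)OC)[C@H]1CC/C(C)=C/CO[Si](c1ccccc1)(c1ccccc1)C(C)(C)C | intermediate
26 | methyl 15-{[tert-butyl(diphenyl)silyl]oxy}-7α-hydroxylabda-8(17),13E-dien-19-oate | C=C1[C@H](O)C[C@@H]2[C@](C)(CCC[C@]2(C)C(=O)OC)[C@H]1CC/C(C)=C/CO[Si](c1ccccc1)(c1ccccc1)C(C)(C)C | intermediate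
27 | methyl 7β-acetoxy-15-{[tert-butyl(diphenyl)silyl]oxy}labda-8(17),13E-dien-19-oate | C=C1[C@@H](OC(C)=O)C[C@@H]2[C@](C)(CCC[C@]2(C)C(=O)OC)[C@H]1CC/C(C)=C/CO[Si](c1ccccc1)(c1ccccc1)C(C)(C)C | intermediate
28 | methyl 7β-acetoxy-15-hydroxylabda-8(17),13E-dien-19-oate, (4S,5R,7S,9R,10R) | C=C1[C@@H](OC(C)=O)C[C@@H]2[C@](C)(CCC[C@]2(C)C(=O)OC)[C@H]1CC/C(C)=C/CO | target

**Summary**

Total step count: 17. Longest linear sequence: 17 steps, from (R)-limonene 1.

Steps most likely to fail:

Step 12. Before the C10 enolate cyclizes, the alkoxide base may remove a C6 proton of the bromomethyl enoate (1,4-loss of HBr to a diene), or the more abundant C2 enolate may be alkylated by a second molecule; ring B may also close in part through the chair with the acrylate unit axial, which would give a cis fusion. The fallback takes free base out of the ring-B closure and sets out from enone 14. Conjugate hydrosilylation (Et3SiH, RhCl(PPh3)3) should give regiospecifically the fully substituted triethylsilyl enol ether (4S,7E)-9-(TBDPSO)-4-(hexa-1,5-dien-2-yl)-3,7-dimethyl-2-(triethylsilyloxy)nona-2,7-diene F1. Cross-metathesis with 17 under the conditions of step 11 should give the silyl enol ether bromide F2. A fluoride source (Bu4N[Ph3SiF2], THF, high dilution) should release the C10 enolate with no other base present and close ring B by the same SN2′ alkylation to 20, which is isolated. A catalytic amount of t-BuOK in t-BuOH/THF then closes ring A, and the fallback comes back to the route at 21.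

Step 15. The ene oxidation may also attack the allylic positions of the side-chain alkene, or go on to the C7 ketone. The fallback deactivates the side-chain alkene more strongly and moves the differentiation of the two oxygens to the end; it sets out from 25. Bu4NF should give the allylic alcohol methyl 15-hydroxylabda-8(17),13E-dien-19-oate F3, and Ac2O/pyridine its acetate methyl 15-acetoxylabda-8(17),13E-dien-19-oate F4 (the geranyl acetate situation, in which SeO2 leaves the oxygenated alkene alone). SeO2/t-BuOOH should then give the 7α-alcohol methyl 15-acetoxy-7α-hydroxylabda-8(17),13E-dien-19-oate F5, and Mitsunobu esterification with AcOH the diacetate methyl 7β,15-diacetoxylabda-8(17),13E-dien-19-oate F6. A lipase (Candida antarctica lipase B, pH 7 buffer/acetone), which hydrolyses primary acetates much faster than hindered secondary ones, should free C15 only, and the fallback comes back at 28.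

Step 16. Acetate may attack C17 in an SN2′ sense, or the activated hindered allylic alcohol may eliminate instead of undergoing SN2 inversion. The fallback sets C7 by reduction instead of substitution and sets out from 26. Dess–Martin oxidation should give the cross-conjugated ketone methyl 15-(TBDPSO)-7-oxolabda-8(17),13E-dien-19-oate F7. Luche reduction (NaBH4, CeCl3·7H2O, MeOH, −78 °C; axial hydride delivery on the α face) should give the equatorial alcohol methyl 15-(TBDPSO)-7β-hydroxylabda-8(17),13E-dien-19-oate F8. Acetylation (Ac2O, DMAP, pyridine) comes back at 27.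

**Further compounds**

F1 | step 12 | (4S,7E)-9-{[tert-butyl(diphenyl)silyl]oxy}-4-(hexa-1,5-dien-2-yl)-3,7-dimethyl-2-(triethylsilyloxy)nona-2,7-diene (enol ether geometry not defined) | CC(O[Si](CC)(CC)CC)=C(C)[C@@H](CC/C(C)=C/CO[Si](c1ccccc1)(c1ccccc1)C(C)(C)C)C(=C)CCC=C
F2 | step 12 | methyl (2Z,7S)-2-(bromomethyl)-7-[(3E)-5-{[tert-butyl(diphenyl)silyl]oxy}-3-methylpent-3-en-1-yl]-8-methyl-6-methylidene-9-(triethylsilyloxy)deca-2,8-dienoate | CC(O[Si](CC)(CC)CC)=C(C)[C@@H](CC/C(C)=C/CO[Si](c1ccccc1)(c1ccccc1)C(C)(C)C)C(=C)CC/C=C(\CBr)C(=O)OC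
F3 | step 15 | methyl 15-hydroxylabda-8(17),13E-dien-19-oate | C=C1CC[C@@H]2[C@](C)(CCC[C@]2(C)C(=O)OC)[C@H]1CC/C(C)=C/CO
F4 | step 15 | methyl 15-acetoxylabda-8(17),13E-dien-19-oate | C=C1CC[C@@H]2[C@](C)(CCC[C@]2(C)C(=O)OC)[C@H]1CC/C(C)=C/COC(C)=O
F5 | step 15 | methyl 15-acetoxy-7α-hydroxylabda-8(17),13E-dien-19-oate | C=C1[C@H](O)C[C@@H]2[C@](C)(CCC[C@]2(C)C(=O)OC)[C@H]1CC/C(C)=C/COC(C)=O
F6 | step 15 | methyl 7β,15-diacetoxylabda-8(17),13E-dien-19-oate | C=C1[C@@H](OC(C)=O)C[C@@H]2[C@](C)(CCC[C@]2(C)C(=O)OC)[C@H]1CC/C(C)=C/COC(C)=O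
F7 | step 16 | methyl 15-{[tert-butyl(diphenyl)silyl]oxy}-7-oxolabda-8(17),13E-dien-19-oate | C=C1C(=O)C[C@@H]2[C@](C)(CCC[C@]2(C)C(=O)OC)[C@H]1CC/C(C)=C/CO[Si](c1ccccc1)(c1ccccc1)C(C)(C)C
F8 | step 16 | methyl 15-{[tert-butyl(diphenyl)silyl]oxy}-7β-hydroxylabda-8(17),13E-dien-19-oate | C=C1[C@@H](O)C[C@@H]2[C@](C)(CCC[C@]2(C)C(=O)OC)[C@H]1CC/C(C)=C/CO[Si](c1ccccc1)(c1ccccc1)C(C)(C)C
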